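How much of the starting material has reacted after 2.0 min when the coupling partner is changed? Each flask holds less starting material than coupling partner, so I take starting material as the limiting reagent and keep its books in fractions of the charge.

in all of them: starting material 5.0 × 10⁻⁴ M; free catalyst 2.5 µM

| charge | coupling partner | remark | time |
|---|---|---|---|
| ash | 2.9 mM | run made earlier |  |
| larch | 4.4 mM | run made earlier |  |
| beta | 2.00 mM |  | 2.0 min |
| theta | 3.00 mM |  | 2.0 min |
| epsilon | 4.50 mM |  | 2.0 min |

| run | time / s | starting material / % | product / % |
|---|---|---|---|
| ash | 30.0 | 86.5 | 9.8 |
| ash | 60.0 | 71.4 | 18.8 |
| ash | 90.0 | 57.7 | 29.3 |
| ash | 120 | 46.6 | 36.9 |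
| larch | 30.0 | 84.5 | 8.8 |
| larch | 60.0 | 70.2 | 17.7 |
| larch | 90.0 | 56.1 | 27.9 |
| larch | 120 | 45.9 | 35.9 |

(scatter of a reading: 1 percentage point)

* part of the starting material that has reacted at the end, beta
* part of the starting material that has reacted at the end, theta
* part of the starting material that has reacted at the end, epsilon
* what raising the concentration of coupling partner from its lowest to its highest value here does to the part of the starting material that has reacted (changes below 5 percentage points count as none) (it falls / it rises / no change)

- what has gone from starting material into another species counts as reacted, even if it can come back

In the ash run at 120 s, 46.6% is still starting material, 36.9% is product, and the remaining 16.5% is in neither column. In the larch run at 120 s the entries are 45.9%, 35.9% and 18.2%. The catalyst charge is 0.500% of the starting material charge, far less than either gap, so most of the gap sits in something other than catalyst. It counts as reacted anyway, so the answer is simply the charge minus what is left: 53.4% in ash and 54.1% in larch. These differ by less than the scatter of one reading, although the coupling partner differs by a factor of 1.52.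

So I carry one quantity. Averaged over both runs, the fraction gone by the last reading divided by that time is 0.269 /min, the mean loss rate. As a straight line it falls 2.3 percentage points short of the mean reading at 60.0 s, but the asked time equals the last reading, so the line needs no stretching. I therefore expect 53.8% in all three flasks, and beta is the least safe, since it has less coupling partner than either run.

The forecast gives 53%, 53.5% and 54%, with the trend no change, holding that "the step consuming starting material does not involve it". Its figures rise slightly from beta to epsilon, where mine stay flat.

The flasks give 52.7% in beta, 54.1% in theta and 54.9% in epsilon. The trend is no change, with a change of 2.2 points, less than the 5 points that would count.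

    catalyst intermediate D → free catalyst + product (k = 9.02 /s)
    starting material + catalyst intermediate A → catalyst intermediate B (k = 31000 /M/s)
    catalyst intermediate C → released group + catalyst intermediate D (k = 2.46 /s)
    starting material + catalyst intermediate B ⇌ idle complex, settled at all times (K = 954 /M)
    coupling partner + free catalyst → catalyst intermediate A (k = 3900 /M/s)
    starting material + released group ⇌ idle adduct, settled at all times (K = 3100 /M)
    catalyst intermediate B ⇌ catalyst intermediate C (K = 0.769, k = 7.74 /s)

In beta at 1.00 min, free catalyst has a half-life of 0.093 s by taking up coupling partner, while catalyst intermediate C has one of 0.28 s by the step of giving off released group taken alone, longer by a factor of 3.01. At that time 25.0% of the catalyst charged is catalyst intermediate C and 8.27% is free catalyst. The mean loss rate puts beta 1 point above its result. Carried to the same flask read at 3.0 min, it gives 80.7%, and that flask has 72.3% reacted.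

The data were computed with made-up constants.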